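# Proposed synthesis of CNP0184936.2 (compound 18)

Flavanone numbering is used throughout. The unprimed unit carries the 5,7-dihydroxy ring A and the primed unit the 5'-hydroxy-7'-methoxy ring A. Compounds 1–18 are defined in the steps and in the compound list.

## The problem

- Compound 18 is a 3,3'-linked biflavanone: two 2-(4-methoxyphenyl)chroman-4-one units joined through the C3–C3' bond, so the four stereocentres C2, C3, C3' and C2' form one contiguous chain.
- All four centres are R, which places the aryl group and the C3–C3' bond cis on each pyranone ring. Apart from the single methyl ether on O7', the molecule is C2-symmetric.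
- The 2,3-cis arrangement is the less stable one. C3 and C3' lie α to ketones and epimerise through the enol, and base can open either ring by retro-oxa-Michael reaction. These centres must therefore be set late, under kinetic control, and must not meet strong acid or base afterwards.
- Once C2 is fixed it can direct protonation at C3, but nothing in the skeleton controls C2 and C2' themselves; they need an external chiral influence.
- The free phloroglucinol-type phenols and the benzylic C2–O1 ethers (activated by the 4-methoxyphenyl groups towards ionisation and hydrogenolysis) restrict the choice of late reagents. Telling O7 from O7' in otherwise identical halves is a separate task.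
- The enabling feature lies in ring A of each unit. O1 on C8a and the acyl carbon C4 on C4a are ortho neighbours, and the oxygens on C5 and C7 are meta to each other with O5 beside C4a. This is the pattern left when a 3,5-dioxygenated benzyne takes up the oxygen and the acyl carbon of a carboxyl group at its two triple-bond carbons.
- Removing both A rings in this way leaves C4–C3(=C2H–Ar)–C3'(=C2'H–Ar)–C4', which is a 2,3-bis(arylidene)succinic acid.

## Retrosynthesis

**18 to 17 (O7'–CH3).** The methyl group on O7' is removed first, giving the C2-symmetric tetraphenol 17. Its two 7-hydroxyls are homotopic, so monomethylation raises no regiochemical question, only the question of one versus two methylations. Carrying the methyl ether through from the start would require two different arynes and a stepwise, unsymmetrical assembly, which would break the twofold key step. The forward reaction needs a neutral methylating agent that ignores the chelated 5-hydroxyls and cannot epimerise C3.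

**17 to 16 (four O–benzyl bonds).** The four phenols are masked as benzyl ethers in 16. Benzyl is preferred over methyl (7-O-demethylation would also attack the anisyl ethers) and over acetal groups (acid would epimerise C3), because it is removed by neutral hydrogenolysis. The ethers must survive n-BuLi at low temperature, fluoride at 125 °C and amine bases.

**16 to 14 (O1–C2, O1'–C2', C3–H, C3'–H).** A twofold retro-oxa-Michael reaction opens both pyranone rings to the achiral bis(2'-hydroxychalcone) 14, and all four stereocentres vanish. Cutting C3–C3' instead (oxidative coupling of two flavanone enolates) would have to control two epimerisable centres in a coupling that gives diastereomer mixtures. Cutting the C2–aryl bonds is considered below as a separate road. The forward step must close two 6-endo rings with catalyst control at C2 and C2' and kinetic protonation at C3 and C3'.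

**14 to 4 plus two molecules of 11, through 12 (O1–C8a and C4–C4a in each half).** This is the key cut. Each ring A is removed as the aryne 12, generated from the silyl triflate 11, and what remains is the diacid 4. The usual chalcone construction (aldol condensation of an acetophenone with an aldehyde) cannot deliver a chalcone whose α-carbon carries a second chalcone. Friedel–Crafts acylation of a phloroglucinol ether with an activated form of 4 would face regiochemical ambiguity and acid-sensitive benzyl ethers. The aryne cut forms both ring-A bonds of each half in one operation with regiochemistry dictated by the benzyloxy group beside the triple bond. It reduces a sixty-carbon compound to a twenty-carbon diacid and two identical aryl pieces. The forward reaction needs carboxylate addition at the correct aryne carbon and acyl transfer faster than protonation.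

**4 to 1 plus two molecules of 2 (both arylidene C=C bonds).** The diacid is the product of a double Stobbe condensation of diethyl succinate 1 with 4-methoxybenzaldehyde 2, followed by saponification. It already contains C2, C3, C3', C2', both C4 carbons and both anisyl groups, with the E,E geometry that the condensation favours.

**11 to 9 to 6 to 5 (O–Tf, C–Si, carbamate).** The silyl triflate 11 comes from the ortho-silyl carbamate 9 by carbamate cleavage and triflation in one flask. Compound 9 comes from carbamate 6 by directed ortho-metalation and silylation at the position between the carbamate and a benzyloxy group. Compound 6 is made from the commercial phenol 5 and isopropyl isocyanate. The carbamate route fixes the silicon position unambiguously, which electrophilic halogenation of 5 would not.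

## Roads not taken

**Alternative 1: oxidative dimerisation to a crossed dilactone.**
- Cut: the C3–C3' bond and both benzylic C–O bonds, back to two molecules of (E)-4-methoxycinnamic acid A2.
- Forward key step: oxidation with Tl(OCOCF3)3 and BF3·OEt2, or at an anode, joins the α-carbons; each carboxyl oxygen captures the benzylic cation of the other half, giving the exo,exo cis-fused bis-lactone A1.
- Merits: one step from a commodity acid makes C3–C3' and all four stereocentres. Read atom by atom, the relative configuration of A1 matches that of 18 without any catalyst. The chosen plan cannot match this, since it leaves all four centres to one late step.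
- Weak points:
  - An achiral oxidant gives A1 as a racemate.
  - The benzylic oxygen on C2 of A1 is acylated by the carbonyl of the other half, whereas O1 of 18 is tied through ring A to the carbonyl of the same half. Each lactone must therefore be opened by a trioxygenated aryl-metal reagent, under basic conditions that endanger C3, and the liberated benzylic hydroxyl must then be replaced by a phenol oxygen.
  - An SN2 replacement inverts C2 and leads into the 2,3-trans series; ionisation at the 4-methoxybenzylic position scrambles it.
- Comparison: the chosen plan keeps C2 trigonal until the ring closes, needs no substitution at a stereogenic benzylic carbon, attaches ring A through both of its bonds in one operation, and draws its absolute configuration from a catalyst instead of a resolution.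

**Alternative 2: double carbonylative Suzuki closure onto a diborylalkene.**
- Cut: the C4–C4a and C4–C3 bonds of both units, with each carbonyl carbon supplied by CO. The precursor A4 already holds both O1–C2 aryl ethers, both C2 stereocentres, two aryl iodides and a (Z)-1,2-diborylalkene.
- Forward key step: Pd(PPh3)4, CO and K2CO3 carry each aryl iodide through oxidative addition and CO insertion; coupling with the alkenyl boronates closes both pyranones to the (Z)-bichromanylidene-dione A3.
- Merits: C2 and C2' are fixed early by dependable asymmetric propargylic chemistry, and no epimerisable centre exists until the end. In securing the absolute configuration at C2 this road is better than the chosen plan, which can only offer a single catalyst-controlled closure.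
- Weak points:
  - The aryl iodides of A4 are flanked on both sides by oxygen substituents, and direct coupling without CO would close five-membered rings.
  - The doubly benzylic-propargylic ethers of A4 ionise easily.
  - A3 has lost C3 and C3'. Delivering both hydrogens to one face of the Z-alkene of C2-symmetric A3 puts one hydrogen cis and the other trans to the aryl group of its own ring, which leads to a cis,trans-biflavanone. Compound 18 needs delivery to opposite faces, that is, stepwise reduction and two kinetic protonations with no chiral catalyst nearby.
  - A4 is many steps away from simple materials.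
- Comparison: both plans end at the same question of kinetic C3 protonation, but the chosen plan asks it on a substrate reached in five steps.

**Alternative 3: twofold asymmetric conjugate arylation of a 3,3'-bichromone.**
- Cut: both C2–aryl bonds, back to the unsymmetrical bichromone A6 and 4-methoxyphenylboronic acid A7.
- Forward key step: Pd(OCOCF3)2 with a chiral pyridine–oxazoline ligand adds the aryl group to each C2=C3 bond. Protonation of the two enolates gives the cis,cis-biflavanone A5, with unit 1 as dibenzyl ether and unit 2 as dimethyl ether.
- Merits: enantioselective arylation of simple chromones is established, and the aryl groups arrive last. A6 carries benzyl on O7 and methyl on O7', so chelation-controlled 5'-O-demethylation and hydrogenolysis of A5 would give 18 without any statistical step. In this respect the road is better than the chosen plan.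
- Weak points:
  - A6 is a 3-substituted, 5,7-dialkoxylated chromone: the β-carbon is hindered by the neighbouring chromone and electronically deactivated.
  - The electron-rich boronic acid A7 is prone to protodeboronation.
  - C3 and C3' again depend on kinetic protonation.
  - A6 must be assembled by cross-coupling two different 3-functionalised chromones.
- Comparison: the chosen plan offers a much shorter approach to the substrate of its asymmetric step, an intramolecular C–O bond formation in place of an intermolecular C–C bond formation at a hindered carbon, and a C2-symmetric substrate in which two catalyst-controlled events reinforce the enantiomeric purity.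

Key step: step 5

Remark on starting material: 3,5-bis(benzyloxy)phenol (5) is taken as a purchased compound.

Remark on step 6: the thiourea pseudoenantiomer that delivers the 2R sense is assigned by a trial closure.

## Route

Step 1
Reactants: 1 diethyl succinate; 2 4-methoxybenzaldehyde (2.2 equiv)
Product: 4 (2E,3E)-2,3-bis(4-methoxybenzylidene)succinic acid, via (2E,3E)-2,3-bis(4-methoxybenzylidene)succinic acid monoethyl ester 3 (not isolated)
Conditions: NaOEt (3 equiv), EtOH, reflux; then 2 M aq NaOH, reflux; then HCl to pH 1, recrystallisation
Reagents that add atoms: sodium hydroxide, [Na+].[OH-] (oxygen of the carboxyl group freed by saponification)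
Why: Two successive Stobbe condensations (aldol addition, γ-lactonisation onto the neighbouring ester, E1cB ring opening) turn both methylene groups of 1 into arylidene groups, with each aryl group anti to its carboxyl carbon for steric reasons, which gives the E,E-diene; hydroxide then saponifies the remaining ethyl ester. Aldehyde 2 has no α-hydrogen and can act only as the electrophile.

Step 2
Reactants: 5 3,5-bis(benzyloxy)phenol
Product: 6 3,5-bis(benzyloxy)phenyl N-isopropylcarbamate
Conditions: i-PrNCO, Et3N (cat.), CH2Cl2, rt
Reagents that add atoms: isopropyl isocyanate, CC(C)N=C=O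
Why: Base-catalysed addition of the phenol to the isocyanate gives the N-isopropyl carbamate, a strong directing group for ortho-metalation that can later be removed under mild conditions.

Step 3
Reactants: 6 3,5-bis(benzyloxy)phenyl N-isopropylcarbamate
Product: 9 3,5-bis(benzyloxy)-2-(trimethylsilyl)phenyl N-isopropylcarbamate, via N-tert-butyldimethylsilyl carbamate 7 (not isolated), via N-tert-butyldimethylsilyl 2-trimethylsilyl carbamate 8 (not isolated)
Conditions: TBSOTf, TMEDA, Et2O, 0 °C to rt; n-BuLi, TMEDA, −78 °C; TMSCl, −78 °C to rt; aq NaHSO4
Reagents that add atoms: chlorotrimethylsilane, C[Si](C)(C)Cl; tert-butyldimethylsilyl triflate, CC(C)(C)[Si](C)(C)OS(=O)(=O)C(F)(F)F (its silyl group stays only in 7 and 8)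
Why: Directed ortho-metalation: after N-silylation in the flask, n-BuLi/TMEDA removes the ring hydrogen flanked by the carbamate oxygen and a benzyloxy group (the two such positions are equivalent), which is more acidic than the position between the two benzyl ethers. The aryllithium is silylated by TMSCl and the N-silyl group is lost in the acidic work-up.

Step 4
Reactants: 9 3,5-bis(benzyloxy)-2-(trimethylsilyl)phenyl N-isopropylcarbamate
Product: 11 3,5-bis(benzyloxy)-2-(trimethylsilyl)phenyl trifluoromethanesulfonate, via 3,5-bis(benzyloxy)-2-(trimethylsilyl)phenol 10 (not isolated)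
Conditions: DBU, Et2NH, MeCN, 40 °C; then PhNTf2, rt
Reagents that add atoms: N-phenylbis(trifluoromethanesulfonimide), O=S(=O)(N(c1ccccc1)S(=O)(=O)C(F)(F)F)C(F)(F)F
Why: DBU converts the N–H carbamate into the phenoxide by E1cB loss of isopropyl isocyanate, which Et2NH traps as a urea; the phenoxide is triflated in the same flask by PhNTf2 to give the ortho-silyl aryl triflate.

Step 5
Reactants: 4 (2E,3E)-2,3-bis(4-methoxybenzylidene)succinic acid; 11 3,5-bis(benzyloxy)-2-(trimethylsilyl)phenyl trifluoromethanesulfonate (two molecules react; 3 equiv used)
Product: 14 (2E,3E)-1,4-bis[2-hydroxy-4,6-bis(benzyloxy)phenyl]-2,3-bis(4-methoxybenzylidene)butane-1,4-dione, via 3,5-bis(benzyloxy)benzyne 12 (not isolated), via mono-insertion keto acid 13 (not isolated)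
Conditions: CsF (8 equiv), THF, 125 °C, sealed tube; then 2 M KOH, EtOH, rt; cold 1 M HCl
Reagents that add atoms: none
Why: Fluoride attacks the silicon of 11 and triflate leaves, so that aryne 12 is released gradually at 125 °C. A cesium carboxylate of 4 adds to the aryne carbon remote from the neighbouring benzyloxy group, because that inductively withdrawing group distorts the triple bond and stabilises the aryl anion that forms beside it. The aryl anion attacks the carbonyl of the aryl ester just formed through a four-membered transition state and the ring opens to the ortho-acyl phenoxide (an anionic Fries-type 1,3-acyl shift); the former carboxyl oxygen thus becomes O1 on C8a and the acyl carbon C4 is bonded to C4a beside the 5-benzyloxy group, and the second carboxylate of 13 repeats the sequence. The closest known reaction type is the fluoride-triggered insertion of arynes into the C–O bond of carboxylic acids to give ortho-hydroxyaryl ketones, which covers α,β-unsaturated acids and 3-alkoxybenzynes. No ring of 18 closes and no stereocentre is formed; the E geometry of both alkenes is carried over from 4. Three selectivities are needed: regioselective capture of 12, secured by the benzyloxy group beside the triple bond; acyl transfer ahead of protonation of the aryl anion, favoured by the high temperature and by the absence of any proton source other than the acid itself; and acyl transfer ahead of conjugate addition of the aryl anion, favoured because the β-carbon is hindered and deactivated by the 4-methoxyphenyl group. Material that has undergone oxa-Michael closure under the basic fluoride conditions is returned to the open phenoxide by the alkaline work-up (E1cB ring opening), which also cleaves aryl esters formed by premature protonation; cold acidification then gives 14.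

Step 6
Reactants: 14 (2E,3E)-1,4-bis[2-hydroxy-4,6-bis(benzyloxy)phenyl]-2,3-bis(4-methoxybenzylidene)butane-1,4-dione
Product: 16 (2R,2'R,3R,3'R)-5,5',7,7'-tetrakis(benzyloxy)-2,2'-bis(4-methoxyphenyl)-[3,3'-bichromane]-4,4'-dione (2,3-cis and 2',3'-cis), via mono-cyclised flavanone–chalcone 15 (not isolated)
Conditions: epi-9-amino-9-deoxycinchona-derived N-[3,5-bis(trifluoromethyl)phenyl]thiourea (20 mol %; quinidine or quinine series, whichever gives the 2R product), toluene, 4 Å molecular sieves, 0 °C to rt, dark
Reagents that add atoms: none
Why: Proposed new method: the quinuclidine nitrogen of the catalyst deprotonates a chelated 2'-hydroxyl while the thiourea binds the ketone, the phenoxide closes on the β-carbon in a 6-endo-trig oxa-Michael addition from the enone face left open by the catalyst (setting C2, then C2'), and the enol is protonated at C3 (then C3') anti to the 2-aryl group, which allylic 1,2-strain with the bulky C3 substituent holds pseudo-axial, so each ring should form 2,3-cis; the closest known reaction type is the cinchona-thiourea-catalysed enantioselective oxa-Michael cyclisation of 2'-hydroxychalcones and their α-alkoxycarbonyl derivatives to flavanones, which has not been shown for α-alkenyl chalcones or with a stereocentre set at C3. Because the two closures on C2-symmetric 14 are controlled independently by the same catalyst, events of the minor sense should end up mostly in the meso cis,cis diastereomer, which is removed by chromatography, so the enantiomeric purity of 16 is expected to exceed the selectivity of a single closure.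

Step 7
Reactants: 16 (2R,2'R,3R,3'R)-5,5',7,7'-tetrakis(benzyloxy)-2,2'-bis(4-methoxyphenyl)-[3,3'-bichromane]-4,4'-dione
Product: 17 (2R,2'R,3R,3'R)-5,5',7,7'-tetrahydroxy-2,2'-bis(4-methoxyphenyl)-[3,3'-bichromane]-4,4'-dione
Conditions: H2 (1 atm), Pd/C (10% palladium on carbon), EtOAc–THF, rt
Reagents that add atoms: none
Why: Hydrogenolysis of the four aryl benzyl ethers on palladium under neutral conditions leaves the ketones, the aryl methyl ethers and the base-sensitive C3 and C3' centres untouched. The reaction is stopped as soon as the benzyl groups are gone, to spare the benzylic C2–O1 bonds.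

Step 8
Reactants: 17 (2R,2'R,3R,3'R)-5,5',7,7'-tetrahydroxy-2,2'-bis(4-methoxyphenyl)-[3,3'-bichromane]-4,4'-dione
Product: 18 (2R,2'R,3R,3'R)-5,5',7-trihydroxy-7'-methoxy-2,2'-bis(4-methoxyphenyl)-[3,3'-bichromane]-4,4'-dione (CNP0184936.2)
Conditions: CH2N2 (about 1 equiv), Et2O–MeOH, 0 °C; partial conversion, unchanged 17 recovered and recycled
Reagents that add atoms: diazomethane, C=[N+]=[N-]
Why: Diazomethane methylates phenols according to acidity and accessibility: the 7- and 7'-hydroxyls (para to the carbonyl groups, not hydrogen-bonded) react, while the chelated 5- and 5'-hydroxyls do not. The two 7-hydroxyls of C2-symmetric 17 are homotopic, so only one monomethyl ether, 18, can form, and the neutral conditions leave the cis C3 centres alone.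

## Compound list

1 | diethyl succinate | CCOC(=O)CCC(=O)OCC | starting material
2 | 4-methoxybenzaldehyde | COc1ccc(C=O)cc1 | starting material
3 | (2E,3E)-2,3-bis(4-methoxybenzylidene)succinic acid monoethyl ester | COc1ccc(/C=C(C(=O)OCC)\C(C(=O)O)=C/c2ccc(OC)cc2)cc1 | intermediate
4 | (2E,3E)-2,3-bis(4-methoxybenzylidene)succinic acid | COc1ccc(/C=C(C(=O)O)\C(C(=O)O)=C/c2ccc(OC)cc2)cc1 | intermediate
5 | 3,5-bis(benzyloxy)phenol | Oc1cc(OCc2ccccc2)cc(OCc2ccccc2)c1 | starting material
6 | 3,5-bis(benzyloxy)phenyl N-isopropylcarbamate | CC(C)NC(=O)Oc1cc(OCc2ccccc2)cc(OCc2ccccc2)c1 | intermediate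
7 | 3,5-bis(benzyloxy)phenyl N-(tert-butyldimethylsilyl)-N-isopropylcarbamate | CC(C)N(C(=O)Oc1cc(OCc2ccccc2)cc(OCc2ccccc2)c1)[Si](C)(C)C(C)(C)C | intermediate
8 | 3,5-bis(benzyloxy)-2-(trimethylsilyl)phenyl N-(tert-butyldimethylsilyl)-N-isopropylcarbamate | CC(C)N(C(=O)Oc1cc(OCc2ccccc2)cc(OCc2ccccc2)c1[Si](C)(C)C)[Si](C)(C)C(C)(C)C | intermediate
9 | 3,5-bis(benzyloxy)-2-(trimethylsilyl)phenyl N-isopropylcarbamate | CC(C)NC(=O)Oc1cc(OCc2ccccc2)cc(OCc2ccccc2)c1[Si](C)(C)C | intermediate
10 | 3,5-bis(benzyloxy)-2-(trimethylsilyl)phenol | C[Si](C)(C)c1c(O)cc(OCc2ccccc2)cc1OCc1ccccc1 | intermediate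
11 | 3,5-bis(benzyloxy)-2-(trimethylsilyl)phenyl trifluoromethanesulfonate | C[Si](C)(C)c1c(OCc2ccccc2)cc(OCc2ccccc2)cc1OS(=O)(=O)C(F)(F)F | intermediate
12 | 3,5-bis(benzyloxy)benzyne (1,2-didehydro-3,5-bis(benzyloxy)benzene) | C1#CC(OCc2ccccc2)=CC(OCc2ccccc2)=C1 | intermediate
13 | (2E,3E)-3-[2-hydroxy-4,6-bis(benzyloxy)benzoyl]-2-(4-methoxybenzylidene)-4-(4-methoxyphenyl)but-3-enoic acid | COc1ccc(/C=C(C(=O)O)\C(C(=O)c2c(O)cc(OCc3ccccc3)cc2OCc2ccccc2)=C/c2ccc(OC)cc2)cc1 | intermediate
14 | (2E,3E)-1,4-bis[2-hydroxy-4,6-bis(benzyloxy)phenyl]-2,3-bis(4-methoxybenzylidene)butane-1,4-dione | COc1ccc(/C=C(C(=O)c2c(O)cc(OCc3ccccc3)cc2OCc2ccccc2)\C(C(=O)c2c(O)cc(OCc3ccccc3)cc2OCc2ccccc2)=C/c2ccc(OC)cc2)cc1 | intermediate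
15 | (2R,3R)-5,7-bis(benzyloxy)-3-[(E)-1-[2-hydroxy-4,6-bis(benzyloxy)benzoyl]-2-(4-methoxyphenyl)ethenyl]-2-(4-methoxyphenyl)chroman-4-one (2,3-cis) | COc1ccc([C@@H]2Oc3cc(OCc4ccccc4)cc(OCc4ccccc4)c3C(=O)[C@@H]2/C(C(=O)c2c(O)cc(OCc3ccccc3)cc2OCc2ccccc2)=C\c2ccc(OC)cc2)cc1 | intermediate
16 | (2R,2'R,3R,3'R)-5,5',7,7'-tetrakis(benzyloxy)-2,2'-bis(4-methoxyphenyl)-[3,3'-bichromane]-4,4'-dione (cis,cis) | COc1ccc([C@@H]2Oc3cc(OCc4ccccc4)cc(OCc4ccccc4)c3C(=O)[C@@H]2[C@H]2C(=O)c3c(OCc4ccccc4)cc(OCc4ccccc4)cc3O[C@H]2c2ccc(OC)cc2)cc1 | intermediate
17 | (2R,2'R,3R,3'R)-5,5',7,7'-tetrahydroxy-2,2'-bis(4-methoxyphenyl)-[3,3'-bichromane]-4,4'-dione (cis,cis) | COc1ccc([C@@H]2Oc3cc(O)cc(O)c3C(=O)[C@@H]2[C@H]2C(=O)c3c(O)cc(O)cc3O[C@H]2c2ccc(OC)cc2)cc1 | intermediate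
18 | (2R,2'R,3R,3'R)-5,5',7-trihydroxy-7'-methoxy-2,2'-bis(4-methoxyphenyl)-[3,3'-bichromane]-4,4'-dione (cis,cis; CNP0184936.2) | COc1ccc([C@@H]2Oc3cc(O)cc(O)c3C(=O)[C@@H]2[C@H]2C(=O)c3c(O)cc(OC)cc3O[C@H]2c2ccc(OC)cc2)cc1 | target

## Step count and least certain steps

Total step count: 8. Longest linear sequence: 7 steps (steps 2 to 8, from 5).

**Step 6 (proposed new method).**
- What may go wrong: closure may be slow, because each enone is α-substituted, carries an electron-rich β-aryl group and is attached to an electron-rich ketone, and a weak amine base may not drive it. Facial selectivity at C2 may be poor. Protonation at C3 may occur from the aryl face, or the amine may epimerise C3 and C3' after closure towards the more stable trans arrangement. The second ring may close under substrate control instead of catalyst control.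
- Fallback (known chemistry), from 14 back to 16:
  - Both rings are closed with an achiral base under mild conditions (catalytic DABCO in toluene, or KF in MeOH at rt), which is the standard chalcone–flavanone isomerisation.
  - The C2-symmetric cis,cis racemate is isolated by chromatography. It consists of 16 and its mirror image, (2S,2'S,3S,3'S)-5,5',7,7'-tetrakis(benzyloxy)-2,2'-bis(4-methoxyphenyl)-[3,3'-bichromane]-4,4'-dione F1.
  - The two enantiomers are separated by preparative chromatography on a polysaccharide carbamate chiral phase, which returns the route to 16.
  - F1 and the unwanted diastereomers are reopened to 14 with KOH in EtOH, as in the work-up of step 5, and cyclised again.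

**Step 5 (key step).**
- What may go wrong: protonation of the aryl anion before acyl transfer, which stops at O-arylation; incomplete second insertion; arylation of the product phenoxide by excess aryne; cycloaddition or ene reaction of the aryne with the styrene-type diene; and thermal or light-induced E/Z isomerisation of the diene.
- Fallback, from 5 and 4 back to 14. It generates the same ortho-metalated aryl ester by a different route:
  - Phenol 5 is brominated ortho to the hydroxyl (NBS, cat. i-Pr2NH, CH2Cl2, 0 °C) to give 2-bromo-3,5-bis(benzyloxy)phenol F2.
  - Diacid 4 is esterified at both carboxyl groups with F2 (EDC·HCl, DMAP, CH2Cl2) to give bis[2-bromo-3,5-bis(benzyloxy)phenyl] (2E,3E)-2,3-bis(4-methoxybenzylidene)succinate F3.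
  - Bromine–lithium exchange on F3 (n-BuLi, THF, −100 °C) triggers the anionic Fries-type 1,3-acyl shift at both ends, returning the route to 14.

**Step 3.**
- What may go wrong: lithiation at a benzylic OCH2 position followed by Wittig rearrangement, or lithiation between the two benzyl ethers, because n-BuLi/TMEDA must discriminate between several acidic sites.
- Fallback, from 5 back to 11, without a deprotonation step:
  - 2-Bromo-3,5-bis(benzyloxy)phenol F2 (made from 5 as described under step 5) is O-silylated with hexamethyldisilazane to [2-bromo-3,5-bis(benzyloxy)phenoxy]trimethylsilane F4.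
  - n-BuLi in THF at −100 °C effects bromine–lithium exchange, which is faster than benzylic deprotonation. A retro-Brook shift of silicon from oxygen to carbon gives the lithium salt of 10.
  - Tf2O is added to the same flask, returning the route to 11.

**Step 7.**
- What may go wrong: reductive opening of the benzylic C2–O1 and C2'–O1' bonds, which the 4-methoxyphenyl groups activate, and epimerisation at C3 on a basic catalyst batch.
- Fallback, from 16 directly to 17: non-reductive debenzylation with BCl3 and pentamethylbenzene as cation scavenger in CH2Cl2 at −78 °C. This cleaves aryl benzyl ethers by Lewis-acid-assisted ionisation and leaves the aryl methyl ethers alone at that temperature. No new compound is involved.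

**Step 8.**
- What may go wrong: methylation of both 7-hydroxyls. The two sites are independent, the outcome is statistical, and doubly methylated material cannot be brought back.
- Fallback, from 17 back to 18. The statistical event is moved to a reversible protection:
  - Compound 17 is silylated with about one equivalent of TBSCl (imidazole, DMF, 0 °C) to give the 7-O-tert-butyldimethylsilyl ether of 17 F5. Any over-silylation is undone with fluoride, which returns the material to 17.
  - The remaining free 7'-hydroxyl of F5 is methylated to completion with excess CH2N2, giving the 7-O-tert-butyldimethylsilyl ether of 18 F6.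
  - The silyl group is removed with HF·pyridine in THF at 0 °C, returning the route to 18.

## Further compounds

F1 | step 6 | (2S,2'S,3S,3'S)-5,5',7,7'-tetrakis(benzyloxy)-2,2'-bis(4-methoxyphenyl)-[3,3'-bichromane]-4,4'-dione (enantiomer of 16) | COc1ccc([C@H]2Oc3cc(OCc4ccccc4)cc(OCc4ccccc4)c3C(=O)[C@H]2[C@@H]2C(=O)c3c(OCc4ccccc4)cc(OCc4ccccc4)cc3O[C@@H]2c2ccc(OC)cc2)cc1
F2 | step 5 | 2-bromo-3,5-bis(benzyloxy)phenol | Oc1cc(OCc2ccccc2)cc(OCc2ccccc2)c1Br
F3 | step 5 | bis[2-bromo-3,5-bis(benzyloxy)phenyl] (2E,3E)-2,3-bis(4-methoxybenzylidene)succinate | COc1ccc(/C=C(C(=O)Oc2cc(OCc3ccccc3)cc(OCc3ccccc3)c2Br)\C(C(=O)Oc2cc(OCc3ccccc3)cc(OCc3ccccc3)c2Br)=C/c2ccc(OC)cc2)cc1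
F4 | step 3 | [2-bromo-3,5-bis(benzyloxy)phenoxy]trimethylsilane | C[Si](C)(C)Oc1cc(OCc2ccccc2)cc(OCc2ccccc2)c1Br
F0 | step 7 | none | none
F5 | step 8 | (2R,2'R,3R,3'R)-7-(tert-butyldimethylsilyloxy)-5,5',7'-trihydroxy-2,2'-bis(4-methoxyphenyl)-[3,3'-bichromane]-4,4'-dione | COc1ccc([C@@H]2Oc3cc(O[Si](C)(C)C(C)(C)C)cc(O)c3C(=O)[C@@H]2[C@H]2C(=O)c3c(O)cc(O)cc3O[C@H]2c2ccc(OC)cc2)cc1
F6 | step 8 | (2R,2'R,3R,3'R)-7-(tert-butyldimethylsilyloxy)-5,5'-dihydroxy-7'-methoxy-2,2'-bis(4-methoxyphenyl)-[3,3'-bichromane]-4,4'-dione | COc1ccc([C@@H]2Oc3cc(O[Si](C)(C)C(C)(C)C)cc(O)c3C(=O)[C@@H]2[C@H]2C(=O)c3c(O)cc(OC)cc3O[C@H]2c2ccc(OC)cc2)cc1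
A1 | alternative 1 | exo,exo-2,6-bis(4-methoxyphenyl)-cis-3,7-dioxabicyclo[3.3.0]octane-4,8-dione, enantiomer whose four carbon centres match those of 18 | COc1ccc([C@@H]2OC(=O)[C@@H]3[C@H]2C(=O)O[C@H]3c2ccc(OC)cc2)cc1
A2 | alternative 1 | (E)-4-methoxycinnamic acid | COc1ccc(/C=C/C(=O)O)cc1
A3 | alternative 2 | (Z)-5,5',7,7'-tetrakis(benzyloxy)-2,2'-bis(4-methoxyphenyl)-[3,3'-bichromanylidene]-4,4'-dione, C2 and C2' configured as in 18 | COc1ccc([C@@H]2Oc3cc(OCc4ccccc4)cc(OCc4ccccc4)c3C(=O)/C2=C2\C(=O)c3c(OCc4ccccc4)cc(OCc4ccccc4)cc3O[C@H]2c2ccc(OC)cc2)cc1
A4 | alternative 2 | (Z)-1,4-bis[2-iodo-3,5-bis(benzyloxy)phenoxy]-1,4-bis(4-methoxyphenyl)-2,3-bis(4,4,5,5-tetramethyl-1,3,2-dioxaborolan-2-yl)but-2-ene, C1 and C4 configured as C2 and C2' of 18 | COc1ccc([C@H](Oc2cc(OCc3ccccc3)cc(OCc3ccccc3)c2I)/C(B2OC(C)(C)C(C)(C)O2)=C(/B2OC(C)(C)C(C)(C)O2)[C@@H](Oc2cc(OCc3ccccc3)cc(OCc3ccccc3)c2I)c2ccc(OC)cc2)cc1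
A5 | alternative 3 | (2R,2'R,3R,3'R)-5,7-bis(benzyloxy)-5',7'-dimethoxy-2,2'-bis(4-methoxyphenyl)-[3,3'-bichromane]-4,4'-dione (cis,cis) | COc1ccc([C@@H]2Oc3cc(OCc4ccccc4)cc(OCc4ccccc4)c3C(=O)[C@@H]2[C@H]2C(=O)c3c(OC)cc(OC)cc3O[C@H]2c2ccc(OC)cc2)cc1
A6 | alternative 3 | 5,7-bis(benzyloxy)-5',7'-dimethoxy-[3,3'-bichromene]-4,4'-dione (3,3'-bichromone) | O=c1c(-c2coc3cc(OC)cc(OC)c3c2=O)coc2cc(OCc3ccccc3)cc(OCc3ccccc3)c12
A7 | alternative 3 | 4-methoxyphenylboronic acid | COc1ccc(B(O)O)cc1
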